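The 1,2-dioxolane is cut at the O1–C5 bond. Because C5 carries a methyl group, it can be born as the Markovnikov carbon of a C5=CH2 alkene; the precursor is an acyclic C3 tertiary hydroperoxide with this 1,1-disubstituted alkene one CH2 (C4) away. A confined chiral Brønsted acid closes the ring (atoms O1, O2, C3, C4, C5) in one 5-exo operation, creating the C5 methyl and the C5 quaternary stereocentre under catalyst control. C3 derives from (R)-mevalonolactone, whose carbinol is folded into an oxetane that hydrogen peroxide opens with inversion. The C2' centre comes from (R)-3-bromo-2-methylpropan-1-ol; the phenyldiene is added last by olefination.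

Key step: step 9

Remark: locants are O1, O2, C3 (acid arm), C4, C5 (side chain) and C1'–C12' along the side chain; of the two antipodes of the IDPi acid, the one that adds oxygen to the Re face of C5 is assumed, to be identified by testing both.

Step 1
Reactants: 1 (R)-mevalonolactone
Product: 2 (3R)-3,5-dihydroxy-N-methoxy-N,3-dimethylpentanamide
Conditions: MeNH(OMe)·HCl, AlMe3, CH2Cl2, 0 °C → rt; aq. Rochelle salt
Reagents that add atoms: N,O-dimethylhydroxylamine hydrochloride, CNOC.Cl
Why: Weinreb aminolysis of the δ-lactone with the aluminium amide opens the ring without touching the tertiary carbinol and differentiates the two arms of mevalonate (amide versus primary alcohol).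

Step 2
Reactants: 2 (3R)-3,5-dihydroxy-N-methoxy-N,3-dimethylpentanamide
Product: 4 N-methoxy-N-methyl-2-[(2R)-2-methyloxetan-2-yl]acetamide, via monotosylate 3 (not isolated)
Conditions: TsCl, Et3N, DMAP (cat.), CH2Cl2, 0 °C; then NaH, THF, 0 °C → rt
Reagents that add atoms: none
Why: Selective sulfonylation of the primary hydroxyl and intramolecular Williamson etherification (4-exo-tet) by the tertiary alkoxide give the oxetane; no bond to the stereocentre is broken, so its configuration is retained.

Step 3
Reactants: 5 (R)-3-bromo-2-methylpropan-1-ol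
Product: 6 (2R)-3-bromo-2-methylpropyl trifluoromethanesulfonate
Conditions: Tf2O, pyridine, CH2Cl2, −78 → −30 °C
Reagents that add atoms: trifluoromethanesulfonic anhydride, O=S(=O)(OS(=O)(=O)C(F)(F)F)C(F)(F)F
Why: O-sulfonylation gives a primary triflate that should outcompete the β-branched bromide as electrophile in the next step; the stereocentre is not involved.

Step 4
Reactants: 6 (2R)-3-bromo-2-methylpropyl trifluoromethanesulfonate; 7 7-bromohept-1-ene
Product: 9 (9R)-10-bromo-9-methyldec-1-ene, via hept-6-en-1-ylmagnesium bromide 8 (not isolated)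
Conditions: 7, Mg, THF, rt; then 6, CuBr·SMe2 (cat.), THF, −78 → −30 °C
Reagents that add atoms: none
Why: Copper-catalysed sp3–sp3 cross-coupling of a Grignard reagent (Kochi-type coupling) should occur at the triflate far faster than at the hindered bromide, which is kept as the handle for step 5.

Step 5
Reactants: 9 (9R)-10-bromo-9-methyldec-1-ene; 4 N-methoxy-N-methyl-2-[(2R)-2-methyloxetan-2-yl]acetamide
Product: 11 (4R)-4-methyl-1-[(2R)-2-methyloxetan-2-yl]dodec-11-en-2-one, via Grignard reagent 10 (not isolated)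
Conditions: 9, Mg, THF, rt; then 4, THF, 0 °C; aq. NH4Cl
Reagents that add atoms: none
Why: Weinreb ketone synthesis, in which the chelated tetrahedral adduct stops at the ketone stage; the oxetane is inert to Grignard reagents at 0 °C.

Step 6
Reactants: 11 (4R)-4-methyl-1-[(2R)-2-methyloxetan-2-yl]dodec-11-en-2-one
Product: 12 (2S)-2-methyl-2-[(4R)-4-methyl-2-methylidenedodec-11-en-1-yl]oxetane
Conditions: Cp2TiMe2, toluene, 65 °C, dark
Reagents that add atoms: dimethyltitanocene Cp2TiMe2, C[Ti](C)(C1C=CC=C1)C1C=CC=C1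
Why: Petasis methylenation is a non-basic carbonyl olefination through Cp2Ti=CH2 and so avoids enolisation and β-elimination of the oxetane oxygen that a basic ylide could cause.

Step 7
Reactants: 12 (2S)-2-methyl-2-[(4R)-4-methyl-2-methylidenedodec-11-en-1-yl]oxetane
Product: 13 (3R,7R)-3-hydroperoxy-3,7-dimethyl-5-methylidenepentadec-14-en-1-ol
Conditions: H2O2 (anhydrous, in Et2O, excess), TMSOTf (0.2 equiv), Et2O, −78 → −20 °C
Reagents that add atoms: hydrogen peroxide, OO
Why: Lewis acid-promoted opening of a 2,2-disubstituted oxetane by hydrogen peroxide takes place at the tertiary carbon in an SN2-like manner with predominant inversion, which turns the mevalonate carbinol into the (R)-configured C3 hydroperoxide; the alkenes should not be protonated in ether at low temperature.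

Step 8
Reactants: 13 (3R,7R)-3-hydroperoxy-3,7-dimethyl-5-methylidenepentadec-14-en-1-ol
Product: 15 (3R,7R)-1-{[tert-butyl(diphenyl)silyl]oxy}-3,7-dimethyl-5-methylidenepentadec-14-en-3-yl hydroperoxide, via bis-silylated hydroperoxide 14 (not isolated)
Conditions: TBDPSCl (2.4 equiv), imidazole, DMF, 0 °C → rt; then K2CO3, MeOH, 0 °C
Reagents that add atoms: tert-butyl(chloro)diphenylsilane, CC(C)(C)[Si](Cl)(c1ccccc1)c1ccccc1
Why: Exhaustive silylation followed by selective methanolysis of the far more labile silyl peroxide (the peroxide anion is the better leaving group at silicon) leaves only the primary alcohol masked, so that it cannot compete by 6-exo hydroalkoxylation in step 9.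

Step 9
Reactants: 15 (3R,7R)-1-{[tert-butyl(diphenyl)silyl]oxy}-3,7-dimethyl-5-methylidenepentadec-14-en-3-yl hydroperoxide
Product: 16 tert-butyl(2-{(3S,5R)-3,5-dimethyl-5-[(2R)-2-methyldec-9-en-1-yl]-1,2-dioxolan-3-yl}ethoxy)diphenylsilane
Conditions: IDPi acid (N,N'-bis(triflyl) imidodiphosphorimidate of 3,3'-bis[3,5-bis(trifluoromethyl)phenyl]-BINOL, 5 mol %), cyclohexane, 25 °C
Reagents that add atoms: none
Why: Proposed new method: the confined chiral acid protonates the CH2 terminus of the 1,1-disubstituted alkene while its counter-anion holds the O–H of the hydroperoxide, and the terminal peroxide oxygen adds to the developing tertiary cation at C5 in a concerted asynchronous step, so the C5 methyl group and the O1–C5 bond arise together. The closest known reaction type is the IDPi-catalysed asymmetric intramolecular hydroalkoxylation of unactivated 1,1-disubstituted alkenols to 2,2-disubstituted tetrahydrofurans, together with the long-known acid- and mercury-promoted cyclisation of unsaturated hydroperoxides to 1,2-dioxolanes. The dioxolane is closed in a 5-exo-trig (Markovnikov) mode. The C5 stereocentre is controlled by the catalyst, which must deliver oxygen to the Re face of C5 and tell the nascent methyl from the C1' methylene; C3 (step 7) and C2' (from 5) are untouched, and because the substrate bias between the two faces is small the catalyst antipode should decide. The step needs chemoselectivity for the 1,1-disubstituted alkene over the terminal one, secured because only the former leads to a tertiary cation, and for the hydroperoxide over the arm oxygen, secured by the silyl ether. A non-basic, weakly nucleophilic hydrocarbon medium is chosen to suppress Hock-type fragmentation of the tertiary hydroperoxide.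

Step 10
Reactants: 16 tert-butyl(2-{(3S,5R)-3,5-dimethyl-5-[(2R)-2-methyldec-9-en-1-yl]-1,2-dioxolan-3-yl}ethoxy)diphenylsilane
Product: 18 (3S,5R)-3-(2-{[tert-butyl(diphenyl)silyl]oxy}ethyl)-3,5-dimethyl-5-[(2R)-2-methyl-9-oxononyl]-1,2-dioxolane, via vicinal diol 17 (not isolated)
Conditions: OsO4 (cat.), NaIO4, 2,6-lutidine, dioxane–H2O, rt
Reagents that add atoms: osmium tetroxide OsO4, O=[Os](=O)(=O)=O (oxygen carrier); sodium periodate NaIO4, [Na+].[O-]I(=O)(=O)=O (terminal oxidant)
Why: Lemieux–Johnson oxidative cleavage (dihydroxylation, then periodate glycol cleavage) of the only remaining alkene gives the aldehyde; a dialkyl peroxide without α-hydrogens and the silyl ether should tolerate these conditions.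

Step 11
Reactants: 18 (3S,5R)-3-(2-{[tert-butyl(diphenyl)silyl]oxy}ethyl)-3,5-dimethyl-5-[(2R)-2-methyl-9-oxononyl]-1,2-dioxolane; 19 diethyl [(2E)-3-phenylprop-2-en-1-yl]phosphonate
Product: 21 tert-butyl(2-{(3S,5R)-3,5-dimethyl-5-[(2R,9E,11E)-2-methyl-12-phenyldodeca-9,11-dien-1-yl]-1,2-dioxolan-3-yl}ethoxy)diphenylsilane, via lithiated phosphonate 20 (not isolated)
Conditions: 19, LiN(SiMe3)2, THF, −78 °C; then 18, −78 → 0 °C
Reagents that add atoms: none
Why: Horner–Wadsworth–Emmons olefination with an allylic phosphonate anion should form the new C9'=C10' bond with E selectivity, while the E geometry of the styryl bond is carried in from 19.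

Step 12
Reactants: 21 tert-butyl(2-{(3S,5R)-3,5-dimethyl-5-[(2R,9E,11E)-2-methyl-12-phenyldodeca-9,11-dien-1-yl]-1,2-dioxolan-3-yl}ethoxy)diphenylsilane
Product: 22 2-{(3S,5R)-3,5-dimethyl-5-[(2R,9E,11E)-2-methyl-12-phenyldodeca-9,11-dien-1-yl]-1,2-dioxolan-3-yl}ethan-1-ol
Conditions: TBAF, THF, 0 °C → rt
Reagents that add atoms: none
Why: Fluoride-mediated desilylation; the fully substituted dialkyl peroxide has no α-hydrogen and should be inert to fluoride.

Step 13
Reactants: 22 2-{(3S,5R)-3,5-dimethyl-5-[(2R,9E,11E)-2-methyl-12-phenyldodeca-9,11-dien-1-yl]-1,2-dioxolan-3-yl}ethan-1-ol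
Product: 23 2-{(3R,5R)-3,5-dimethyl-5-[(2R,9E,11E)-2-methyl-12-phenyldodeca-9,11-dien-1-yl]-1,2-dioxolan-3-yl}acetic acid
Conditions: TEMPO (cat.), PhI(OAc)2, MeCN–H2O (pH 7 buffer), rt
Reagents that add atoms: water, O
Why: Oxoammonium (TEMPO)-catalysed oxidation of the primary alcohol through the aldehyde hydrate to the carboxylic acid is mild enough for the conjugated diene and the peroxide, and no stereocentre is affected (the C3 descriptor changes from S to R only through the priority change of the arm).

Compound list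
1 | (R)-mevalonolactone | C[C@@]1(O)CCOC(=O)C1 | starting material
2 | (3R)-3,5-dihydroxy-N-methoxy-N,3-dimethylpentanamide | C[C@@](O)(CCO)CC(=O)N(C)OC | intermediate
3 | (3R)-3-hydroxy-5-[methoxy(methyl)amino]-3-methyl-5-oxopentyl 4-methylbenzenesulfonate (not isolated) | C[C@@](O)(CCOS(=O)(=O)c1ccc(C)cc1)CC(=O)N(C)OC | intermediate
4 | N-methoxy-N-methyl-2-[(2R)-2-methyloxetan-2-yl]acetamide | C[C@]1(CC(=O)N(C)OC)CCO1 | intermediate
5 | (R)-3-bromo-2-methylpropan-1-ol | OC[C@@H](C)CBr | starting material
6 | (2R)-3-bromo-2-methylpropyl trifluoromethanesulfonate | FC(F)(F)S(=O)(=O)OC[C@@H](C)CBr | intermediate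
7 | 7-bromohept-1-ene | C=CCCCCCBr | starting material
8 | hept-6-en-1-ylmagnesium bromide (not isolated) | C=CCCCCC[Mg]Br | intermediate
9 | (9R)-10-bromo-9-methyldec-1-ene | BrC[C@H](C)CCCCCCC=C | intermediate
10 | [(2R)-2-methyldec-9-en-1-yl]magnesium bromide (not isolated) | Br[Mg]C[C@H](C)CCCCCCC=C | intermediate
11 | (4R)-4-methyl-1-[(2R)-2-methyloxetan-2-yl]dodec-11-en-2-one | C[C@]1(CC(=O)C[C@H](C)CCCCCCC=C)CCO1 | intermediate
12 | (2S)-2-methyl-2-[(4R)-4-methyl-2-methylidenedodec-11-en-1-yl]oxetane | C[C@]1(CC(=C)C[C@H](C)CCCCCCC=C)CCO1 | intermediate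
13 | (3R,7R)-3-hydroperoxy-3,7-dimethyl-5-methylidenepentadec-14-en-1-ol | C[C@@](OO)(CC(=C)C[C@H](C)CCCCCCC=C)CCO | intermediate
14 | bis-TBDPS derivative of 13, silyl ether at O1 and silyl peroxide at C3 (not isolated) | C[C@@](OO[Si](c1ccccc1)(c1ccccc1)C(C)(C)C)(CC(=C)C[C@H](C)CCCCCCC=C)CCO[Si](c1ccccc1)(c1ccccc1)C(C)(C)C | intermediate
15 | (3R,7R)-1-{[tert-butyl(diphenyl)silyl]oxy}-3,7-dimethyl-5-methylidenepentadec-14-en-3-yl hydroperoxide | C[C@@](OO)(CC(=C)C[C@H](C)CCCCCCC=C)CCO[Si](c1ccccc1)(c1ccccc1)C(C)(C)C | intermediate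
16 | tert-butyl(2-{(3S,5R)-3,5-dimethyl-5-[(2R)-2-methyldec-9-en-1-yl]-1,2-dioxolan-3-yl}ethoxy)diphenylsilane | C[C@H](CCCCCCC=C)C[C@]1(C)C[C@](C)(CCO[Si](c2ccccc2)(c2ccccc2)C(C)(C)C)OO1 | intermediate
17 | vicinal diol from 16, 9,10-dihydroxy-2-methyldecyl side chain, both carbinol epimers (not isolated) | C[C@H](CCCCCCC(O)CO)C[C@]1(C)C[C@](C)(CCO[Si](c2ccccc2)(c2ccccc2)C(C)(C)C)OO1 | intermediate
18 | (3S,5R)-3-(2-{[tert-butyl(diphenyl)silyl]oxy}ethyl)-3,5-dimethyl-5-[(2R)-2-methyl-9-oxononyl]-1,2-dioxolane | C[C@H](CCCCCCC=O)C[C@]1(C)C[C@](C)(CCO[Si](c2ccccc2)(c2ccccc2)C(C)(C)C)OO1 | intermediate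
19 | diethyl [(2E)-3-phenylprop-2-en-1-yl]phosphonate (diethyl cinnamylphosphonate) | CCOP(=O)(OCC)C/C=C/c1ccccc1 | starting material
20 | lithium salt of 19, α-phosphonyl allyl anion (not isolated) | [Li+].CCOP(=O)(OCC)[CH-]/C=C/c1ccccc1 | intermediate
21 | tert-butyl(2-{(3S,5R)-3,5-dimethyl-5-[(2R,9E,11E)-2-methyl-12-phenyldodeca-9,11-dien-1-yl]-1,2-dioxolan-3-yl}ethoxy)diphenylsilane | C[C@H](CCCCCC/C=C/C=C/c1ccccc1)C[C@]1(C)C[C@](C)(CCO[Si](c2ccccc2)(c2ccccc2)C(C)(C)C)OO1 | intermediate
22 | 2-{(3S,5R)-3,5-dimethyl-5-[(2R,9E,11E)-2-methyl-12-phenyldodeca-9,11-dien-1-yl]-1,2-dioxolan-3-yl}ethan-1-ol | C[C@H](CCCCCC/C=C/C=C/c1ccccc1)C[C@]1(C)C[C@](C)(CCO)OO1 | intermediate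
23 | 2-{(3R,5R)-3,5-dimethyl-5-[(2R,9E,11E)-2-methyl-12-phenyldodeca-9,11-dien-1-yl]-1,2-dioxolan-3-yl}acetic acid | C[C@H](CCCCCC/C=C/C=C/c1ccccc1)C[C@]1(C)C[C@](C)(CC(=O)O)OO1 | target

Total step count: 13. Longest linear sequence: 11 steps (steps 1, 2, 5–13; the branch through steps 3, 4, 5–13 is equally long).

Steps most likely to fail

1. Step 9 (Proposed new method). The acid may trigger Hock-type fragmentation of the tertiary hydroperoxide, turnover may be slow because a hydroperoxide is a weaker base than an alcohol, or the catalyst may not discriminate the two faces of C5 well enough. Fallback with known chemistry, from 15: cycloperoxymercuration with Hg(OAc)2 in CH2Cl2 (cat. HClO4, 0 °C) closes the same ring 5-exo and should give the acetoxymercuriomethyl dioxolane F1 together with its C5 epimer F2. Reduction with NaBH4 in aqueous NaOH then replaces mercury by hydrogen to give 16 and its C5 epimer F3, which is removed by chromatography. The route is rejoined at 16; C5 is then not controlled but separated.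

2. Step 7. Partial ionisation to a tertiary cation would erode the configuration at C3, the acid could add peroxide to the 1,1-disubstituted alkene, and product hydroperoxide could attack unreacted oxetane. Fallback, from 12, reverses the order of C–O bond formation. Mukaiyama–Isayama hydroperoxysilylation (Co(acac)2 cat., O2, Et3SiH, EtOH, rt; the more substituted alkene should react first, silane limiting) gives the tertiary triethylsilyl peroxide F4 and its C5 epimer F5. Catalytic TMSOTf in CH2Cl2 at −78 °C should then drive the known intramolecular 5-exo opening of the oxetane by the peroxide oxygen, with inversion at C3 and loss of the silyl group on work-up, to give the dioxolane alcohol F6 and its C5 epimer F7 (removed by chromatography). Silylation of F6 (TBDPSCl, imidazole) returns to 16.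

3. Step 11. Incomplete E selectivity at the new C9'=C10' bond, or enolisation and self-condensation of the aldehyde under the basic conditions, would give a diene mixture that is hard to purify. Fallback, from 16: cross-metathesis of the terminal alkene with vinylboronic acid pinacol ester (second-generation Hoveyda–Grubbs catalyst, CH2Cl2, 40 °C) should give the (E)-alkenyl pinacol boronate F8. Stereoretentive Suzuki–Miyaura coupling with (E)-β-bromostyrene (Pd(PPh3)4, aq. K3PO4, THF, 50 °C) then gives 21 directly, bypassing 17–20.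

Further compounds
F1 | step 9 | 16 in which the C5 methyl is CH2HgOAc, configuration at C5 as in 16 | C[C@H](CCCCCCC=C)C[C@]1(C[Hg]OC(C)=O)C[C@](C)(CCO[Si](c2ccccc2)(c2ccccc2)C(C)(C)C)OO1
F2 | step 9 | C5 epimer of F1 | C[C@H](CCCCCCC=C)C[C@@]1(C[Hg]OC(C)=O)C[C@](C)(CCO[Si](c2ccccc2)(c2ccccc2)C(C)(C)C)OO1
F3 | step 9 | C5 epimer of 16 | C[C@H](CCCCCCC=C)C[C@@]1(C)C[C@](C)(CCO[Si](c2ccccc2)(c2ccccc2)C(C)(C)C)OO1
F4 | step 7 | triethylsilyl peroxide from 12, oxetane intact, C5(CH3)(OOSiEt3) with the configuration needed for 16 | C[C@]1(C[C@](C)(OO[Si](CC)(CC)CC)C[C@H](C)CCCCCCC=C)CCO1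
F5 | step 7 | C5 epimer of F4 | C[C@]1(C[C@@](C)(OO[Si](CC)(CC)CC)C[C@H](C)CCCCCCC=C)CCO1
F6 | step 7 | 2-{(3S,5R)-3,5-dimethyl-5-[(2R)-2-methyldec-9-en-1-yl]-1,2-dioxolan-3-yl}ethan-1-ol | C[C@H](CCCCCCC=C)C[C@]1(C)C[C@](C)(CCO)OO1
F7 | step 7 | C5 epimer of F6 | C[C@H](CCCCCCC=C)C[C@@]1(C)C[C@](C)(CCO)OO1
F8 | step 11 | 16 in which the terminal CH=CH2 is (E)-CH=CH–B(pinacolato) | C[C@H](CCCCCC/C=C/B1OC(C)(C)C(C)(C)O1)C[C@]1(C)C[C@](C)(CCO[Si](c2ccccc2)(c2ccccc2)C(C)(C)C)OO1
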